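The biaryl bond is cut (Suzuki–Miyaura) into two halves that both derive from one bromo-oxolane, 15. Acid isomerises part of 15 into the aryltetralin half. The oxolane (O1, C2–C5) is not closed as a five-membered ring: it grows from the oxirane of an enantiopure trans-2-aryl-3-(1-benzylvinyl)oxirane. In one operation the copper-catalysed vinyloxirane rearrangement shifts O1 from C3 to the terminal methylene carbon (C5). It keeps the O1–C2(H)Ar bond with its stereocentre and leaves a C3=C4 alkene bearing the C4 benzyl group. The feature exploited is the allylic O1–C3/C4(benzyl)=C5 array hidden in the ring. C4–OH and C3–CH2OH then follow by anti addition opposite to the aryl group.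

Key step: step 7

Assumption: the stereodescriptors of the SMILES are taken literally, so the oxolane is (2R,3R,4S) with aryl, CH2OH and benzyl all cis, and the tetralin is (2S,3S,4S) in naphthalen-2-ol numbering. Oxolane numbering O1, C2 (aryl), C3 (CH2OH), C4 (OH, benzyl), C5 is used throughout.

Step 1
Reactants: 1 5-bromovanillin (3-bromo-4-hydroxy-5-methoxybenzaldehyde)
Product: 2 4-(benzyloxy)-3-bromo-5-methoxybenzaldehyde
Conditions: BnBr, K2CO3, DMF, 50 °C
Reagents that add atoms: benzyl bromide, BrCc1ccccc1
Why: Williamson ether synthesis, in which the acidic phenol is alkylated by the benzylic bromide while aldehyde and aryl bromide are inert to K2CO3.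

Step 2
Reactants: 3 4-bromo-2-methoxyphenol
Product: 4 1-(benzyloxy)-4-bromo-2-methoxybenzene
Conditions: BnBr, K2CO3, DMF, 50 °C
Reagents that add atoms: benzyl bromide, BrCc1ccccc1
Why: Williamson ether synthesis of the phenol, giving an ether that survives Grignard formation and all later steps.

Step 3
Reactants: 4 1-(benzyloxy)-4-bromo-2-methoxybenzene; 5 3-chloro-2-(chloromethyl)prop-1-ene
Product: 7 1-(benzyloxy)-4-[2-(chloromethyl)prop-2-en-1-yl]-2-methoxybenzene, via arylmagnesium bromide 6 (not isolated)
Conditions: Mg, THF, reflux; then added to 5 (3 equiv), CuI (5 mol %), THF, -20 to 0 °C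
Reagents that add atoms: none
Why: Copper-catalysed allylic substitution of a Grignard reagent, in which SN2 and SN2' attack on the symmetrical dichloride give the same product and the excess of 5 suppresses a second substitution.

Step 4
Reactants: 7 1-(benzyloxy)-4-[2-(chloromethyl)prop-2-en-1-yl]-2-methoxybenzene
Product: 8 diethyl {2-[4-(benzyloxy)-3-methoxybenzyl]prop-2-en-1-yl}phosphonate
Conditions: P(OEt)3 (neat, excess), NaI (10 mol %), 130 °C
Reagents that add atoms: triethyl phosphite, CCOP(OCC)OCC
Why: Michaelis–Arbuzov reaction, in which the primary allylic chloride (activated by iodide exchange) alkylates phosphorus and chloride dealkylates the phosphonium salt.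

Step 5
Reactants: 8 diethyl {2-[4-(benzyloxy)-3-methoxybenzyl]prop-2-en-1-yl}phosphonate; 2 4-(benzyloxy)-3-bromo-5-methoxybenzaldehyde
Product: 10 2-(benzyloxy)-5-{(1E)-3-[4-(benzyloxy)-3-methoxybenzyl]buta-1,3-dien-1-yl}-1-bromo-3-methoxybenzene, via lithiated phosphonate 9 (not isolated)
Conditions: n-BuLi (1.0 equiv), THF, -78 °C; then 2, DMPU, -78 °C to rt
Reagents that add atoms: none
Why: Horner–Wadsworth–Emmons olefination, in which the allylic phosphonate carbanion reacts at its alpha carbon with the aromatic aldehyde, reversible addition funnels to the E-alkene, and the aryl bromide never meets free n-BuLi.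

Step 6
Reactants: 10 the (E)-1-aryl-3-benzylbuta-1,3-diene
Product: 11 (2S,3S)-2-[4-(benzyloxy)-3-bromo-5-methoxyphenyl]-3-{3-[4-(benzyloxy)-3-methoxyphenyl]prop-1-en-2-yl}oxirane (trans)
Conditions: 1,2:4,5-di-O-isopropylidene-β-L-erythro-2,3-hexodiulo-2,6-pyranose (30 mol %), KHSO5 (as Oxone, 2KHSO5·KHSO4·K2SO4), K2CO3, Bu4NHSO4, MeCN/dimethoxymethane/aqueous Na2B4O7 buffer (pH 10.5), 0 °C
Reagents that add atoms: potassium peroxymonosulfate, [K+].[O-]S(=O)(=O)OO
Why: Shi epoxidation, in which the chiral dioxirane attacks the trans-disubstituted styrenyl alkene through a spiro transition state much faster than the 1,1-disubstituted alkene; the L-series ketone should give the (2S,3S)-oxirane, the mirror image of the (R,R) sense known for the D-fructose ketone with trans-β-methylstyrene, and this sets C2.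

Step 7
Reactants: 11 the (2S,3S)-vinyloxirane
Product: 12 (2R)-2-[4-(benzyloxy)-3-bromo-5-methoxyphenyl]-4-[4-(benzyloxy)-3-methoxybenzyl]-2,5-dihydrofuran
Conditions: Cu(hfacac)2 (5 mol %), toluene, 110–150 °C, sealed tube, N2
Reagents that add atoms: none
Why: Divalent copper in Cu(hfacac)2 binds the oxirane oxygen, and the allylic C3–O1 bond, which overlaps with the neighbouring 1,1-disubstituted alkene, opens to a copper alkoxide/allyl cation pair (or the equivalent oxa-cupracycle). In the s-cis conformer O1 re-closes on the terminal methylene carbon, so the three-membered ring O1–C2–C3 grows by the two alkene carbons into the 2,5-dihydrofuran; this is the known copper-catalysed vinyloxirane to 2,5-dihydrofuran ring expansion. The closure is formally 5-endo-trig on the allyl terminus, which is open to a cationic or metal-templated pathway. No new stereocentre is formed: C2 keeps its configuration because the O1–C2 bond is never broken, and the C3 centre of 11 is erased. The selectivity needed is allylic against benzylic C–O cleavage (the latter leads to Meinwald-type carbonyl isomers); the para-benzyloxy group is twisted out of conjugation by its bromine and methoxy neighbours, which also withdraw inductively from the meta positions, so the benzylic cation is poorly stabilised. The product carries the benzyl group on C4 and an unsubstituted C3, the pattern needed for the two facial operations that follow.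

Step 8
Reactants: 12 the (2R)-2,5-dihydrofuran
Product: 13 (1R,4S,5S)-4-[4-(benzyloxy)-3-bromo-5-methoxyphenyl]-1-[4-(benzyloxy)-3-methoxybenzyl]-3,6-dioxabicyclo[3.1.0]hexane (oxirane oxygen trans to the aryl group)
Conditions: dimethyldioxirane (acetone solution), CH2Cl2, -20 to 0 °C
Reagents that add atoms: dimethyldioxirane, CC1(C)OO1
Why: Dioxirane epoxidation under neutral conditions, in which the trisubstituted C3=C4 alkene is attacked on the ring face opposite to the C2 aryl group; this fixes the C4–O bond trans to the aryl group and places the benzyl group cis to it.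

Step 9
Reactants: 13 the 3,4-epoxyoxolane
Product: 15 (3S,4R,5R)-5-[4-(benzyloxy)-3-bromo-5-methoxyphenyl]-3-[4-(benzyloxy)-3-methoxybenzyl]-4-(hydroxymethyl)oxolan-3-ol (all-cis), via silane 14 (not isolated)
Conditions: (iPrO)Me2SiCH2MgCl (from ClCH2SiMe2(OiPr) and Mg), CuI (20 mol %), THF, -30 °C to rt; crude 14 then 30 % H2O2, KF, KHCO3, THF/MeOH, rt
Reagents that add atoms: (isopropoxydimethylsilyl)methylmagnesium chloride, CC(C)O[Si](C)(C)C[Mg]Cl; hydrogen peroxide, OO
Why: Copper-catalysed Grignard opening of an epoxide followed by Tamao oxidation; SN2 attack at the secondary C3 anti to the oxirane oxygen inverts C3 and puts the new carbon cis to aryl and benzyl, the C4–O bond survives as the tertiary alcohol, and the C–Si bond is then oxidised to the primary alcohol.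

Step 10
Reactants: 15 the all-cis bromo-oxolane (about half of the material)
Product: 16 (2S,3S,4S)-6-(benzyloxy)-4-[4-(benzyloxy)-3-bromo-5-methoxyphenyl]-2,3-bis(hydroxymethyl)-7-methoxy-1,2,3,4-tetrahydronaphthalen-2-ol
Conditions: CF3SO3H (10 mol %), CH2Cl2/(CF3)2CHOH 4:1, 0 °C
Reagents that add atoms: none
Why: Acid-induced ring opening and intramolecular Friedel–Crafts alkylation (the olivil to cycloolivil type isomerisation), in which strain in the all-cis oxolane helps ionisation of the benzylic C2–O1 bond and the benzyl ring attacks para to its methoxy group in a six-membered closure; the new tetralin C4 centre forms trans to the neighbouring CH2OH because the aryl group takes the pseudo-equatorial position, and the other two centres are untouched.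

Step 11
Reactants: 16 the bromo-aryltetralin triol
Product: 17 the pinacol boronate of 16 (Bpin in place of Br)
Conditions: B2pin2, PdCl2(dppf) (5 mol %), KOAc, 1,4-dioxane, 90 °C
Reagents that add atoms: bis(pinacolato)diboron, CC1(C)OB(OC1(C)C)B1OC(C)(C)C(C)(C)O1
Why: Miyaura borylation, in which zerovalent palladium inserts into the aryl bromide and the acetate-ligated complex transmetallates with the diboron reagent; free alcohols and benzyl ethers are tolerated.

Step 12
Reactants: 17 the aryltetralin boronate; 15 the all-cis bromo-oxolane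
Product: 18 tetra-O-benzyl ether of the target (5,5'-linked biaryl)
Conditions: Pd(OAc)2 (5 mol %), SPhos (10 mol %), K3PO4, toluene/H2O, 80 °C
Reagents that add atoms: none
Why: Suzuki–Miyaura coupling with a bulky biarylphosphine that handles one ortho benzyloxy group on each partner; the basic medium leaves the acid-labile oxolane intact and a biaryl with only two ortho substituents has no stable axis.

Step 13
Reactants: 18 the tetra-O-benzyl ether
Product: 19 CNP0344108.1 (target)
Conditions: H2 (1 atm), Pd/C (10 wt %), EtOAc/MeOH, rt, stopped when uptake for four benzyl groups ends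
Reagents that add atoms: none
Why: Catalytic hydrogenolysis of four aryl benzyl ethers in neutral medium, which are cleaved faster than the secondary benzylic C2–O1 bond of the oxolane and without any acid that could isomerise the all-cis ring.

Compound list
1 | 5-bromovanillin | COc1cc(C=O)cc(Br)c1O | starting material
2 | 4-(benzyloxy)-3-bromo-5-methoxybenzaldehyde | COc1cc(C=O)cc(Br)c1OCc1ccccc1 | intermediate
3 | 4-bromo-2-methoxyphenol | COc1cc(Br)ccc1O | starting material
4 | 1-(benzyloxy)-4-bromo-2-methoxybenzene | COc1cc(Br)ccc1OCc1ccccc1 | intermediate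
5 | 3-chloro-2-(chloromethyl)prop-1-ene | C=C(CCl)CCl | starting material
6 | [4-(benzyloxy)-3-methoxyphenyl]magnesium bromide | COc1cc([Mg]Br)ccc1OCc1ccccc1 | intermediate
7 | 1-(benzyloxy)-4-[2-(chloromethyl)prop-2-en-1-yl]-2-methoxybenzene | COc1cc(CC(=C)CCl)ccc1OCc1ccccc1 | intermediate
8 | diethyl {2-[4-(benzyloxy)-3-methoxybenzyl]prop-2-en-1-yl}phosphonate | COc1cc(CC(=C)CP(=O)(OCC)OCC)ccc1OCc1ccccc1 | intermediate
9 | alpha-lithiated phosphonate 8 | COc1cc(CC(=C)C([Li])P(=O)(OCC)OCC)ccc1OCc1ccccc1 | intermediate
10 | (E)-1-aryl-3-benzylbuta-1,3-diene | COc1cc(CC(=C)/C=C/c2cc(OC)c(OCc3ccccc3)c(Br)c2)ccc1OCc1ccccc1 | intermediate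
11 | (2S,3S)-trans-2-aryl-3-(1-benzylvinyl)oxirane | COc1cc(CC(=C)[C@@H]2O[C@H]2c2cc(OC)c(OCc3ccccc3)c(Br)c2)ccc1OCc1ccccc1 | intermediate
12 | (2R)-2-aryl-4-benzyl-2,5-dihydrofuran | COc1cc(CC2=C[C@H](c3cc(OC)c(OCc4ccccc4)c(Br)c3)OC2)ccc1OCc1ccccc1 | intermediate
13 | (1R,4S,5S)-4-aryl-1-benzyl-3,6-dioxabicyclo[3.1.0]hexane | COc1cc(C[C@@]23CO[C@@H](c4cc(OC)c(OCc5ccccc5)c(Br)c4)[C@@H]2O3)ccc1OCc1ccccc1 | intermediate
14 | all-cis oxolan-3-ol with CH2SiMe2(OiPr) on C3 | COc1cc(C[C@@]2(O)CO[C@@H](c3cc(OC)c(OCc4ccccc4)c(Br)c3)[C@H]2C[Si](C)(C)OC(C)C)ccc1OCc1ccccc1 | intermediate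
15 | (3S,4R,5R)-5-aryl-3-benzyl-4-(hydroxymethyl)oxolan-3-ol (bromo, di-O-benzyl) | COc1cc(C[C@@]2(O)CO[C@@H](c3cc(OC)c(OCc4ccccc4)c(Br)c3)[C@H]2CO)ccc1OCc1ccccc1 | intermediate
16 | (2S,3S,4S)-bromo-aryltetralin triol (di-O-benzyl) | Brc1cc([C@H]2c3cc(OCc4ccccc4)c(OC)cc3C[C@@](O)(CO)[C@@H]2CO)cc(OC)c1OCc1ccccc1 | intermediate
17 | pinacol boronate of 16 | CC1(C)OB(OC1(C)C)c1cc([C@H]2c3cc(OCc4ccccc4)c(OC)cc3C[C@@](O)(CO)[C@@H]2CO)cc(OC)c1OCc1ccccc1 | intermediate
18 | tetra-O-benzyl ether of the target | COc1cc(C[C@@]2(O)CO[C@@H](c3cc(OC)c(OCc4ccccc4)c(-c4cc([C@H]5c6cc(OCc7ccccc7)c(OC)cc6C[C@@](O)(CO)[C@@H]5CO)cc(OC)c4OCc4ccccc4)c3)[C@H]2CO)ccc1OCc1ccccc1 | intermediate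
19 | CNP0344108.1 | COc1cc(C[C@@]2(O)CO[C@@H](c3cc(OC)c(O)c(-c4cc([C@H]5c6cc(O)c(OC)cc6C[C@@](O)(CO)[C@@H]5CO)cc(OC)c4O)c3)[C@H]2CO)ccc1O | target

Total step count: 13. Longest linear sequence: 12 steps (from 3 through steps 2–13).

Steps most likely to fail

Step 7. Heterolysis of the benzylic C2–O1 bond may compete, followed by hydride or vinyl shift to carbonyl isomers. Proton loss to a dienol may also compete with ring growth. The fallback sets out from 2 and 7 and comes back at 12. Addition of Zn(CH=CH2)2 to 2 with the enantiomer of 3-exo-morpholinoisoborneol that gives the R alcohol (the dextrorotatory ligand, by analogy with diethylzinc additions) should give the (R)-allylic alcohol F1. Williamson etherification of its sodium alkoxide (NaH, DMF) with allylic chloride 7 gives the bis-allylic ether F2. Ring-closing metathesis with the second-generation Grubbs catalyst (CH2Cl2, reflux) closes the trisubstituted alkene of 12 without ever handling the labile oxirane.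

Step 9. SN2 attack at C3 may be slow, because the nucleophile must pass on the ring face that carries the aryl group. Attack at C4, halohydrin formation by the magnesium halide or Lewis-acid-induced rearrangement of the epoxide could then take over. The fallback sets out from 12 and comes back at 15, and it delivers hydrogen rather than carbon to C3, from the open face.
- Dihydroxylation (OsO4 cat., N-methylmorpholine N-oxide) anti to the aryl group gives the cis-diol F3.
- Dess–Martin oxidation of the secondary alcohol gives the ketol F4. Its C2 centre is epimerisable, but its more stable epimer has aryl and benzyl cis, both pseudo-equatorial.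
- Methylenation with Cp2TiMe2 (toluene, 70 °C) gives the 3-methylene alcohol F5.
- Hydroboration with 9-BBN from the face opposite to aryl and benzyl, then H2O2/NaOH, gives 15.

Step 10. Ionisation of the benzylic ether of the rather electron-poor aryl group may be sluggish. Competing ionisation of the tertiary alcohol or loss of benzyl ethers under the stronger acid then needed could follow. The fallback sets out from 15 and comes back at 16, and it separates activation from cyclisation.
- Acetyl bromide (CH2Cl2, rt) cleaves the benzylic ether and acetylates the primary alcohol, giving the open-chain benzylic bromide diacetate F6.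
- AgOSO2CF3 with 2,6-di-tert-butylpyridine (CH2Cl2, -40 °C) abstracts bromide and triggers the Friedel–Crafts closure to the tetralin diacetate F7.
- K2CO3/MeOH removes the acetates to give 16.

Further compounds
F1 | step 7 | (R)-1-[4-(benzyloxy)-3-bromo-5-methoxyphenyl]prop-2-en-1-ol | C=C[C@@H](O)c1cc(OC)c(OCc2ccccc2)c(Br)c1
F2 | step 7 | (R)-1-arylallyl 2-[4-(benzyloxy)-3-methoxybenzyl]allyl ether | C=C[C@@H](OCC(=C)Cc1ccc(OCc2ccccc2)c(OC)c1)c1cc(OC)c(OCc2ccccc2)c(Br)c1
F3 | step 9 | 2-aryl-4-benzyloxolane-3,4-diol (both OH cis to each other and trans to aryl) | COc1cc(C[C@@]2(O)CO[C@@H](c3cc(OC)c(OCc4ccccc4)c(Br)c3)[C@@H]2O)ccc1OCc1ccccc1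
F4 | step 9 | 2-aryl-4-benzyl-4-hydroxyoxolan-3-one (aryl cis to benzyl) | COc1cc(C[C@@]2(O)CO[C@@H](c3cc(OC)c(OCc4ccccc4)c(Br)c3)C2=O)ccc1OCc1ccccc1
F5 | step 9 | 5-aryl-3-benzyl-4-methylideneoxolan-3-ol (aryl cis to benzyl) | COc1cc(C[C@@]2(O)CO[C@@H](c3cc(OC)c(OCc4ccccc4)c(Br)c3)C2=C)ccc1OCc1ccccc1
F6 | step 10 | open-chain benzylic bromide diacetate (epimers at the C–Br carbon) | COc1cc(C[C@@](O)(COC(C)=O)[C@H](COC(C)=O)C(Br)c2cc(OC)c(OCc3ccccc3)c(Br)c2)ccc1OCc1ccccc1
F7 | step 10 | diacetate of 16 | Brc1cc([C@H]2c3cc(OCc4ccccc4)c(OC)cc3C[C@@](O)(COC(C)=O)[C@@H]2COC(C)=O)cc(OC)c1OCc1ccccc1
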